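## Retrosynthetic overview

1. The target comes from its C15 silyl ether by desilylation; that ether comes from one chromium-mediated closure of a fully functionalised open chain, which forms the C6–C7 bond (the farnesyl C1→C10 closure of germacrene biosynthesis) and then the C6–O–C12 lactone.
2. The ring closure is deliberately left to the end: the chain already carries the C8 ester side chain, the epoxide, the cis,cis-diene and the C15 oxygen, so the closing step sets C6 and C7 and only a desilylation follows.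
3. The oxirane is made, as in the biosynthesis, by face-selective epoxidation of the E C1=C10 olefin (Shi), at the chain stage, because the cyclic 1(10),2,4-triene is expected to electrocyclise.
4. The chain comes from methacrolein, acetylene and orthoacetate (Johnson–Claisen), a proline aminoxylation for C8–O, an olefination for C11–C13, a 2-butyne-1,4-diol derivative for C4–C6/C15 (Sonogashira, Lindlar), and 4-methylfuranone for the side chain.
5. Ring order: oxirane, then ten-membered carbocycle, then γ-lactone (the last two in one flask).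

Assumption: positions use germacrane numbering (C6 lactone carbinol, C8 ester carbinol, C1/C10 oxirane, C15 = CH2OH on C4, C11–C13 = acrylate unit on C7, C12 the carbonyl); racemic 3 suffices because its stereocentre is destroyed in step 2.

## Route

Step 1
Reactants: 1 methacrolein; 2 ethynylmagnesium bromide
Product: 3 2-methylpent-1-en-4-yn-3-ol (racemic)
Conditions: THF, −78 to 0 °C; aq. NH4Cl
Reagents that add atoms: none
Why: 1,2-addition of the alkynyl Grignard reagent to the enal gives the allylic/propargylic alcohol, whose stereocentre need not be controlled because it disappears in step 2.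

Step 2
Reactants: 3 2-methylpent-1-en-4-yn-3-ol; 4 triethyl orthoacetate
Product: 5 ethyl (4E)-4-methylhept-4-en-6-ynoate
Conditions: MeC(OEt)3 (6 equiv), EtCO2H (cat.), 140 °C, EtOH distilled off
Reagents that add atoms: none
Why: Johnson–Claisen rearrangement through a chair transition state with the ethynyl group equatorial delivers C7–C9 and sets the E-trisubstituted C10=C1 olefin (expected about 9:1, minor Z isomer removed by chromatography).

Step 3
Reactants: 5 ethyl (4E)-4-methylhept-4-en-6-ynoate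
Product: 6 (4E)-4-methylhept-4-en-6-ynal
Conditions: iBu2AlH (1.05 equiv), CH2Cl2, −78 °C; aq. potassium sodium tartrate
Reagents that add atoms: none
Why: Partial ester reduction stops at the aluminium hemiacetal at −78 °C and releases the aldehyde on work-up (DIBAL-H reduction).

Step 4
Reactants: 7 trimethyl 2-phosphonoacrylate; 8 4-methoxybenzyl alcohol
Product: 9 methyl 2-(dimethoxyphosphoryl)-3-[(4-methoxybenzyl)oxy]propanoate (racemic)
Conditions: NaH (5 mol%), THF, 0 °C
Reagents that add atoms: none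
Why: Base-catalysed oxa-Michael addition of the benzylic alcohol to the vinylphosphonate gives the olefination reagent that carries C11, C12 and a masked C13 oxygen.

Step 5
Reactants: 6 (4E)-4-methylhept-4-en-6-ynal; 9 methyl 2-(dimethoxyphosphoryl)-3-[(4-methoxybenzyl)oxy]propanoate
Product: 12 methyl (2E,4R,6E)-4-hydroxy-2-{[(4-methoxybenzyl)oxy]methyl}-6-methylnona-2,6-dien-8-ynoate, via aminooxy aldehyde 10 (not isolated), via aminooxy enoate 11 (not isolated)
Conditions: L-proline (20 mol%), PhNO (0.9 equiv), DMSO, 23 °C, 15 min; then 9, LiCl, DBU, MeCN, 0 °C; then Cu(OAc)2 (30 mol%), MeOH, 23 °C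
Reagents that add atoms: nitrosobenzene, O=Nc1ccccc1
Why: The L-proline enamine takes up the nitroso oxygen on one face (O-selective nitroso aldol, hydrogen-bonded transition state) to set C8 as R, the labile aminooxy aldehyde is trapped at once by Masamune–Roush Horner–Wadsworth–Emmons olefination (E enoate, the minor 2Z isomer lactonises and is separated), and copper-catalysed N–O cleavage frees the C8 hydroxyl.

Step 6
Reactants: 12 methyl (2E,4R,6E)-4-hydroxy-2-{[(4-methoxybenzyl)oxy]methyl}-6-methylnona-2,6-dien-8-ynoate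
Product: 13 methyl (2E,4R)-5-[(2R,3R)-3-ethynyl-2-methyloxiran-2-yl]-4-hydroxy-2-{[(4-methoxybenzyl)oxy]methyl}pent-2-enoate
Conditions: Shi ketone (D-fructose-derived, 30 mol%), KHSO5 (Oxone), K2CO3, Bu4NHSO4, MeCN/CH2(OMe)2/aq. Na2B4O7 buffer, 0 °C
Reagents that add atoms: potassium peroxymonosulfate, [K+].[O-]S(=O)(=O)OO
Why: Shi asymmetric epoxidation through the spiro transition state oxidises only the electron-rich E-trisubstituted enyne olefin (the enoate is inert) and sets C1 and C10 as R,R under catalyst control.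

Step 7
Reactants: 14 4-{[tert-butyl(dimethyl)silyl]oxy}but-2-yn-1-ol
Product: 15 (2Z)-4-{[tert-butyl(dimethyl)silyl]oxy}-3-iodobut-2-en-1-ol
Conditions: NaAlH2(OCH2CH2OMe)2, THF, 0 °C; then I2, −78 °C
Reagents that add atoms: iodine, II
Why: Hydroxyl-directed trans-hydroalumination puts aluminium on the distal alkyne carbon cis to CH2OH, and iodinolysis with retention gives the Z vinyl iodide that encodes the cis C4=C5 geometry with C15 on C4.

Step 8
Reactants: 15 (2Z)-4-{[tert-butyl(dimethyl)silyl]oxy}-3-iodobut-2-en-1-ol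
Product: 16 (2Z)-4-{[tert-butyl(dimethyl)silyl]oxy}-3-iodobut-2-enal
Conditions: MnO2, CH2Cl2, 23 °C
Reagents that add atoms: none
Why: Manganese dioxide oxidises the allylic alcohol to the enal with retention of the Z geometry and without touching the vinyl iodide or the silyl ether.

Step 9
Reactants: 13 methyl (2E,4R)-5-[(2R,3R)-3-ethynyl-2-methyloxiran-2-yl]-4-hydroxy-2-{[(4-methoxybenzyl)oxy]methyl}pent-2-enoate; 16 (2Z)-4-{[tert-butyl(dimethyl)silyl]oxy}-3-iodobut-2-enal
Product: 17 methyl (2E,4R)-5-{(2R,3R)-3-[(3E)-3-({[tert-butyl(dimethyl)silyl]oxy}methyl)-5-oxopent-3-en-1-yn-1-yl]-2-methyloxiran-2-yl}-4-hydroxy-2-{[(4-methoxybenzyl)oxy]methyl}pent-2-enoate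
Conditions: PdCl2(PPh3)2 (5 mol%), CuI (10 mol%), iPr2NEt, THF, 0 to 23 °C
Reagents that add atoms: none
Why: Sonogashira coupling, in which oxidative addition of zerovalent palladium to the β-iodoenal outruns ionisation of the propargylic epoxide and proceeds with retention, so that C3 ends up cis to the aldehyde carbon C6.

Step 10
Reactants: 18 4-methylfuran-2(5H)-one
Product: 20 (2Z)-4-(acetyloxy)-3-methylbut-2-enoic acid, via sodium hydroxy enoate 19 (not isolated)
Conditions: NaOH (1.0 equiv), H2O/THF, 0 to 23 °C; freeze-dry; Ac2O, pyridine, DMAP (cat.), 0 °C; cold 1 M HCl work-up, used at once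
Reagents that add atoms: sodium hydroxide, [Na+].[OH-]; acetic anhydride, CC(=O)OC(C)=O
Why: Hydroxide opens the butenolide to the hydroxy carboxylate whose Z geometry is fixed by the former ring, and O-acetylation of the salt before acidification traps the open form that would otherwise relactonise (saponification then acetylation).

Step 11
Reactants: 17 (the enynal from step 9); 20 (2Z)-4-(acetyloxy)-3-methylbut-2-enoic acid
Product: 21 methyl (2E,4R)-4-{[(2Z)-4-(acetyloxy)-3-methylbut-2-enoyl]oxy}-5-{(2R,3R)-3-[(3E)-3-({[tert-butyl(dimethyl)silyl]oxy}methyl)-5-oxopent-3-en-1-yn-1-yl]-2-methyloxiran-2-yl}-2-{[(4-methoxybenzyl)oxy]methyl}pent-2-enoate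
Conditions: DCC, DMAP (10 mol%), CH2Cl2, 0 to 23 °C
Reagents that add atoms: none
Why: Steglich esterification of the only free hydroxyl (C8) installs the complete side chain without touching C8, and carbodiimide activation at 0 °C avoids the acid chloride/amine conditions that would isomerise or deconjugate the Z enoate.

Step 12
Reactants: 21 (the C8 ester from step 11)
Product: 22 methyl (2E,4R)-4-{[(2Z)-4-(acetyloxy)-3-methylbut-2-enoyl]oxy}-5-{(2R,3R)-3-[(3E)-3-({[tert-butyl(dimethyl)silyl]oxy}methyl)-5-oxopent-3-en-1-yn-1-yl]-2-methyloxiran-2-yl}-2-(hydroxymethyl)pent-2-enoate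
Conditions: DDQ, CH2Cl2/pH 7 phosphate buffer, 0 °C
Reagents that add atoms: none
Why: Oxidative cleavage of the 4-methoxybenzyl ether by DDQ (hydride abstraction, then hydrolysis) frees the C13 alcohol while the buffered medium spares the propargylic epoxide, the silyl ether and the esters.

Step 13
Reactants: 22 (the C13 alcohol from step 12)
Product: 23 methyl (2E,4R)-4-{[(2Z)-4-(acetyloxy)-3-methylbut-2-enoyl]oxy}-5-{(2R,3R)-3-[(1Z,3E)-3-({[tert-butyl(dimethyl)silyl]oxy}methyl)-5-oxopenta-1,3-dien-1-yl]-2-methyloxiran-2-yl}-2-(hydroxymethyl)pent-2-enoate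
Conditions: H2 (1 atm), Pd/CaCO3 poisoned with Pb(OAc)2, quinoline, EtOAc, 0 °C; used crude
Reagents that add atoms: none
Why: Lindlar semihydrogenation delivers one equivalent of hydrogen syn to the alkyne to give the cis C2=C3 olefin and hence the cis,cis-dienal, with quinoline and low temperature suppressing over-reduction and hydrogenolysis of the new vinyl epoxide.

Step 14
Reactants: 23 (the cis,cis-dienal from step 13)
Product: 24 methyl (2Z,4R)-4-{[(2Z)-4-(acetyloxy)-3-methylbut-2-enoyl]oxy}-2-(bromomethyl)-5-{(2R,3R)-3-[(1Z,3E)-3-({[tert-butyl(dimethyl)silyl]oxy}methyl)-5-oxopenta-1,3-dien-1-yl]-2-methyloxiran-2-yl}pent-2-enoate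
Conditions: NBS, Me2S, CH2Cl2, −30 to 0 °C; used at once
Reagents that add atoms: N-bromosuccinimide, O=C1CCC(=O)N1Br
Why: Corey–Kim bromination converts the only free hydroxyl (primary, allylic) through its alkoxysulfonium salt into the bromide under neutral conditions that spare the aldehyde and the acid-sensitive dienyl epoxide.

Step 15
Reactants: 24 (the allylic bromide from step 14)
Product: 26 (1R,6R,7R,8R,10R)-8-{[(2Z)-4-acetoxy-3-methylbut-2-enoyl]oxy}-15-{[tert-butyl(dimethyl)silyl]oxy}-1,10-epoxygermacra-2Z,4E,11(13)-trien-12,6-olide, via hydroxy ester 25 (not isolated)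
Conditions: CrCl2 (10 equiv), DMF/THF, slow addition of 24 to 0.002 M, 23 °C; aq. NH4Cl
Reagents that add atoms: none
Why: Proposed new method: chromium dichloride turns the bromide into a 2-(methoxycarbonyl)allylchromium species that adds through C7 to the C6 aldehyde in a closed six-membered transition state inside the forming ten-membered ring (pre-folded by the cis,cis-diene), and the resulting trivalent chromium alkoxide lactonises onto C12, so that the carbocycle, C6 (R), C7 (R) and the trans-lactone should arise together under the influence of C8 (expected major isomer, not assured); the closest known reaction type is the intramolecular Nozaki–Hiyama–Kishi allylation of 2-(bromomethyl)acrylates used for simpler germacranolides, and the untested elements are the allylic acyloxy group (possible 1,4-elimination), the cis,cis-dienal and the dienyl epoxide.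

Step 16
Reactants: 26 (the silyl-protected macrolide from step 15)
Product: 27 (1R,6R,7R,8R,10R)-8-{[(2Z)-4-acetoxy-3-methylbut-2-enoyl]oxy}-1,10-epoxy-15-hydroxygermacra-2Z,4E,11(13)-trien-12,6-olide (target)
Conditions: HF·pyridine, pyridine, THF, 0 °C
Reagents that add atoms: none
Why: Fluoride cleaves the primary allylic silyl ether, and the pyridine-buffered reagent is mild enough for the dienyl epoxide, the α-methylene lactone and the acetate, with no stereocentre affected.

## Compound list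

1 | methacrolein | C=C(C)C=O | starting material
2 | ethynylmagnesium bromide | C#C[Mg]Br | starting material
3 | 2-methylpent-1-en-4-yn-3-ol (racemic) | C=C(C)C(O)C#C | intermediate
4 | triethyl orthoacetate | CC(OCC)(OCC)OCC | starting material
5 | ethyl (4E)-4-methylhept-4-en-6-ynoate | CCOC(=O)CC/C(C)=C/C#C | intermediate
6 | (4E)-4-methylhept-4-en-6-ynal | O=CCC/C(C)=C/C#C | intermediate
7 | trimethyl 2-phosphonoacrylate | C=C(C(=O)OC)P(=O)(OC)OC | starting material
8 | 4-methoxybenzyl alcohol | COc1ccc(CO)cc1 | starting material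
9 | methyl 2-(dimethoxyphosphoryl)-3-[(4-methoxybenzyl)oxy]propanoate (racemic) | COC(=O)C(COCc1ccc(OC)cc1)P(=O)(OC)OC | intermediate
10 | (2R,4E)-4-methyl-2-[(phenylamino)oxy]hept-4-en-6-ynal | O=C[C@H](ONc1ccccc1)C/C(C)=C/C#C | intermediate (not isolated)
11 | methyl (2E,4R,6E)-2-{[(4-methoxybenzyl)oxy]methyl}-6-methyl-4-[(phenylamino)oxy]nona-2,6-dien-8-ynoate | COC(=O)/C(COCc1ccc(OC)cc1)=C/[C@H](ONc1ccccc1)C/C(C)=C/C#C | intermediate (not isolated)
12 | methyl (2E,4R,6E)-4-hydroxy-2-{[(4-methoxybenzyl)oxy]methyl}-6-methylnona-2,6-dien-8-ynoate | COC(=O)/C(COCc1ccc(OC)cc1)=C/[C@H](O)C/C(C)=C/C#C | intermediate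
13 | methyl (2E,4R)-5-[(2R,3R)-3-ethynyl-2-methyloxiran-2-yl]-4-hydroxy-2-{[(4-methoxybenzyl)oxy]methyl}pent-2-enoate | COC(=O)/C(COCc1ccc(OC)cc1)=C/[C@H](O)C[C@@]1(C)O[C@@H]1C#C | intermediate
14 | 4-{[tert-butyl(dimethyl)silyl]oxy}but-2-yn-1-ol | OCC#CCO[Si](C)(C)C(C)(C)C | starting material
15 | (2Z)-4-{[tert-butyl(dimethyl)silyl]oxy}-3-iodobut-2-en-1-ol | OC/C=C(\I)CO[Si](C)(C)C(C)(C)C | intermediate
16 | (2Z)-4-{[tert-butyl(dimethyl)silyl]oxy}-3-iodobut-2-enal | O=C/C=C(\I)CO[Si](C)(C)C(C)(C)C | intermediate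
17 | methyl (2E,4R)-5-{(2R,3R)-3-[(3E)-3-({[tert-butyl(dimethyl)silyl]oxy}methyl)-5-oxopent-3-en-1-yn-1-yl]-2-methyloxiran-2-yl}-4-hydroxy-2-{[(4-methoxybenzyl)oxy]methyl}pent-2-enoate | COC(=O)/C(COCc1ccc(OC)cc1)=C/[C@H](O)C[C@@]1(C)O[C@@H]1C#C/C(CO[Si](C)(C)C(C)(C)C)=C\C=O | intermediate
18 | 4-methylfuran-2(5H)-one | CC1=CC(=O)OC1 | starting material
19 | sodium (2Z)-4-hydroxy-3-methylbut-2-enoate | [Na+].[O-]C(=O)/C=C(/C)CO | intermediate (not isolated)
20 | (2Z)-4-(acetyloxy)-3-methylbut-2-enoic acid | OC(=O)/C=C(/C)COC(C)=O | intermediate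
21 | methyl (2E,4R)-4-{[(2Z)-4-(acetyloxy)-3-methylbut-2-enoyl]oxy}-5-{(2R,3R)-3-[(3E)-3-({[tert-butyl(dimethyl)silyl]oxy}methyl)-5-oxopent-3-en-1-yn-1-yl]-2-methyloxiran-2-yl}-2-{[(4-methoxybenzyl)oxy]methyl}pent-2-enoate | COC(=O)/C(COCc1ccc(OC)cc1)=C/[C@H](OC(=O)/C=C(/C)COC(C)=O)C[C@@]1(C)O[C@@H]1C#C/C(CO[Si](C)(C)C(C)(C)C)=C\C=O | intermediate
22 | methyl (2E,4R)-4-{[(2Z)-4-(acetyloxy)-3-methylbut-2-enoyl]oxy}-5-{(2R,3R)-3-[(3E)-3-({[tert-butyl(dimethyl)silyl]oxy}methyl)-5-oxopent-3-en-1-yn-1-yl]-2-methyloxiran-2-yl}-2-(hydroxymethyl)pent-2-enoate | COC(=O)/C(CO)=C/[C@H](OC(=O)/C=C(/C)COC(C)=O)C[C@@]1(C)O[C@@H]1C#C/C(CO[Si](C)(C)C(C)(C)C)=C\C=O | intermediate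
23 | methyl (2E,4R)-4-{[(2Z)-4-(acetyloxy)-3-methylbut-2-enoyl]oxy}-5-{(2R,3R)-3-[(1Z,3E)-3-({[tert-butyl(dimethyl)silyl]oxy}methyl)-5-oxopenta-1,3-dien-1-yl]-2-methyloxiran-2-yl}-2-(hydroxymethyl)pent-2-enoate | COC(=O)/C(CO)=C/[C@H](OC(=O)/C=C(/C)COC(C)=O)C[C@@]1(C)O[C@@H]1/C=C\C(CO[Si](C)(C)C(C)(C)C)=C/C=O | intermediate
24 | methyl (2Z,4R)-4-{[(2Z)-4-(acetyloxy)-3-methylbut-2-enoyl]oxy}-2-(bromomethyl)-5-{(2R,3R)-3-[(1Z,3E)-3-({[tert-butyl(dimethyl)silyl]oxy}methyl)-5-oxopenta-1,3-dien-1-yl]-2-methyloxiran-2-yl}pent-2-enoate | COC(=O)/C(CBr)=C/[C@H](OC(=O)/C=C(/C)COC(C)=O)C[C@@]1(C)O[C@@H]1/C=C\C(CO[Si](C)(C)C(C)(C)C)=C/C=O | intermediate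
25 | methyl (1R,6R,7S,8R,10R)-8-{[(2Z)-4-acetoxy-3-methylbut-2-enoyl]oxy}-15-{[tert-butyl(dimethyl)silyl]oxy}-1,10-epoxy-6-hydroxygermacra-2Z,4E,11(13)-trien-12-oate | C=C(C(=O)OC)[C@H]1[C@H](O)/C=C(CO[Si](C)(C)C(C)(C)C)\C=C/[C@H]2O[C@]2(C)C[C@H]1OC(=O)/C=C(/C)COC(C)=O | intermediate (not isolated)
26 | (1R,6R,7R,8R,10R)-8-{[(2Z)-4-acetoxy-3-methylbut-2-enoyl]oxy}-15-{[tert-butyl(dimethyl)silyl]oxy}-1,10-epoxygermacra-2Z,4E,11(13)-trien-12,6-olide | C=C1C(=O)O[C@@H]2/C=C(CO[Si](C)(C)C(C)(C)C)\C=C/[C@H]3O[C@]3(C)C[C@@H](OC(=O)/C=C(/C)COC(C)=O)[C@@H]12 | intermediate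
27 | (1R,6R,7R,8R,10R)-8-{[(2Z)-4-acetoxy-3-methylbut-2-enoyl]oxy}-1,10-epoxy-15-hydroxygermacra-2Z,4E,11(13)-trien-12,6-olide (CNP0292814.1) | C=C1C(=O)O[C@@H]2/C=C(CO)\C=C/[C@H]3O[C@]3(C)C[C@@H](OC(=O)/C=C(/C)COC(C)=O)[C@@H]12 | target

## Step count and risks

Total step count: 16. Longest linear sequence: 12 steps (1, 2, 3, 5, 6, 9, 11, 12, 13, 14, 15, 16).

The three steps most likely to fail:

Step 15 (ring closure). The allylchromium species may lose the C8 carboxylate by 1,4-elimination, and the facial selectivity at C6/C7 is not assured. The fallback closes the ring on the free C8 alcohol and esterifies afterwards; it sets out from 17 and comes back at 26. Compound 17 is not acylated. DDQ in buffered CH2Cl2 removes the benzyl ether to give methyl (2E,4R)-5-{(2R,3R)-3-[(3E)-3-({[tert-butyl(dimethyl)silyl]oxy}methyl)-5-oxopent-3-en-1-yn-1-yl]-2-methyloxiran-2-yl}-4-hydroxy-2-(hydroxymethyl)pent-2-enoate F1. Lindlar semihydrogenation gives methyl (2E,4R)-5-{(2R,3R)-3-[(1Z,3E)-3-({[tert-butyl(dimethyl)silyl]oxy}methyl)-5-oxopenta-1,3-dien-1-yl]-2-methyloxiran-2-yl}-4-hydroxy-2-(hydroxymethyl)pent-2-enoate F2. Me2S/NBS at −30 °C brominates only the primary allylic alcohol to give methyl (2Z,4R)-2-(bromomethyl)-5-{(2R,3R)-3-[(1Z,3E)-3-({[tert-butyl(dimethyl)silyl]oxy}methyl)-5-oxopenta-1,3-dien-1-yl]-2-methyloxiran-2-yl}-4-hydroxypent-2-enoate F3. CrCl2 then closes the ring with C8 present as a chromium alkoxide, which is no leaving group and can direct the aldehyde, to give (1R,6R,7R,8R,10R)-15-{[tert-butyl(dimethyl)silyl]oxy}-1,10-epoxy-8-hydroxygermacra-2Z,4E,11(13)-trien-12,6-olide F4. DCC/DMAP esterification with 20 returns to 26.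

Step 5 (three operations in one flask). The olefination with the new α-branched phosphonate 9 may be too slow for the labile aminooxy aldehyde. The fallback uses an isolable α-acyloxy aldehyde; it sets out from 6 and comes back at 12. Aldehyde 6 is oxidised with benzoyl peroxide under enamine catalysis by the 2-tritylpyrrolidine enantiomer that gives the 2R product, to give (2R,4E)-4-methyl-1-oxohept-4-en-6-yn-2-yl benzoate F5. Masamune–Roush olefination with 9 (LiCl, DBU, MeCN) gives methyl (2E,4R,6E)-4-(benzoyloxy)-2-{[(4-methoxybenzyl)oxy]methyl}-6-methylnona-2,6-dien-8-ynoate F6. K2CO3 (cat.) in MeOH removes the benzoate and returns to 12.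

Step 9 (palladium next to a propargylic epoxide, with a base-sensitive Z-iodoenal). Zerovalent palladium may open the epoxide to an allenyl species. The fallback couples before the epoxide exists; it sets out from 12 and 15 and comes back at 17. Compound 12 is coupled with iodo alcohol 15 under the same Sonogashira conditions to give methyl (2E,4R,6E,10E)-10-({[tert-butyl(dimethyl)silyl]oxy}methyl)-4,12-dihydroxy-2-{[(4-methoxybenzyl)oxy]methyl}-6-methyldodeca-2,6,10-trien-8-ynoate F7. Shi epoxidation then acts only on the electron-rich E C10=C1 olefin (the other trisubstituted olefin is flanked by two allylic oxygens and conjugated to the alkyne) to give methyl (2E,4R)-5-{(2R,3R)-3-[(3E)-3-({[tert-butyl(dimethyl)silyl]oxy}methyl)-5-hydroxypent-3-en-1-yn-1-yl]-2-methyloxiran-2-yl}-4-hydroxy-2-{[(4-methoxybenzyl)oxy]methyl}pent-2-enoate F8. MnO2 oxidation of the allylic alcohol returns to 17.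

## Further compounds

F1 | step 15 | methyl (2E,4R)-5-{(2R,3R)-3-[(3E)-3-({[tert-butyl(dimethyl)silyl]oxy}methyl)-5-oxopent-3-en-1-yn-1-yl]-2-methyloxiran-2-yl}-4-hydroxy-2-(hydroxymethyl)pent-2-enoate | COC(=O)/C(CO)=C/[C@H](O)C[C@@]1(C)O[C@@H]1C#C/C(CO[Si](C)(C)C(C)(C)C)=C\C=O
F2 | step 15 | methyl (2E,4R)-5-{(2R,3R)-3-[(1Z,3E)-3-({[tert-butyl(dimethyl)silyl]oxy}methyl)-5-oxopenta-1,3-dien-1-yl]-2-methyloxiran-2-yl}-4-hydroxy-2-(hydroxymethyl)pent-2-enoate | COC(=O)/C(CO)=C/[C@H](O)C[C@@]1(C)O[C@@H]1/C=C\C(CO[Si](C)(C)C(C)(C)C)=C/C=O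
F3 | step 15 | methyl (2Z,4R)-2-(bromomethyl)-5-{(2R,3R)-3-[(1Z,3E)-3-({[tert-butyl(dimethyl)silyl]oxy}methyl)-5-oxopenta-1,3-dien-1-yl]-2-methyloxiran-2-yl}-4-hydroxypent-2-enoate | COC(=O)/C(CBr)=C/[C@H](O)C[C@@]1(C)O[C@@H]1/C=C\C(CO[Si](C)(C)C(C)(C)C)=C/C=O
F4 | step 15 | (1R,6R,7R,8R,10R)-15-{[tert-butyl(dimethyl)silyl]oxy}-1,10-epoxy-8-hydroxygermacra-2Z,4E,11(13)-trien-12,6-olide | C=C1C(=O)O[C@@H]2/C=C(CO[Si](C)(C)C(C)(C)C)\C=C/[C@H]3O[C@]3(C)C[C@@H](O)[C@@H]12
F5 | step 5 | (2R,4E)-4-methyl-1-oxohept-4-en-6-yn-2-yl benzoate | O=C[C@H](OC(=O)c1ccccc1)C/C(C)=C/C#C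
F6 | step 5 | methyl (2E,4R,6E)-4-(benzoyloxy)-2-{[(4-methoxybenzyl)oxy]methyl}-6-methylnona-2,6-dien-8-ynoate | COC(=O)/C(COCc1ccc(OC)cc1)=C/[C@H](OC(=O)c1ccccc1)C/C(C)=C/C#C
F7 | step 9 | methyl (2E,4R,6E,10E)-10-({[tert-butyl(dimethyl)silyl]oxy}methyl)-4,12-dihydroxy-2-{[(4-methoxybenzyl)oxy]methyl}-6-methyldodeca-2,6,10-trien-8-ynoate | COC(=O)/C(COCc1ccc(OC)cc1)=C/[C@H](O)C/C(C)=C/C#C/C(CO[Si](C)(C)C(C)(C)C)=C\CO
F8 | step 9 | methyl (2E,4R)-5-{(2R,3R)-3-[(3E)-3-({[tert-butyl(dimethyl)silyl]oxy}methyl)-5-hydroxypent-3-en-1-yn-1-yl]-2-methyloxiran-2-yl}-4-hydroxy-2-{[(4-methoxybenzyl)oxy]methyl}pent-2-enoate | COC(=O)/C(COCc1ccc(OC)cc1)=C/[C@H](O)C[C@@]1(C)O[C@@H]1C#C/C(CO[Si](C)(C)C(C)(C)C)=C\CO
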